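The cyclohexene ring of the 3a,4,5,7a-tetrahydro-1H-indene core (C3a, C4, C5, C6=C7, C7a) is a Diels–Alder retron. A biomimetic intramolecular [4+2] cycloaddition of an open-chain hexaenoic acid joins the ring-fusion carbons C3a–C7a and the two quaternary carbons C4–C5. It closes the cyclopentene and the cyclohexene at once and sets four stereocentres from the single C1 methyl stereocentre. In the precursor the 2,3-alkene is the dienophile, the 7,9-diene the diene, and the cis 4,5-alkene plus C6 the three-atom tether that becomes C1–C3 of the cyclopentene. The precursor is assembled from methyl (S)-3-hydroxy-2-methylpropanoate by olefinations and one Stille coupling.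

Key step: step 13

Remark: ring locants C1–C7a are those of the 1H-indene core of 26, chain locants are those of acid 25; compounds 13, 15 and 17 are taken as purchasable reagents.

Step 1
Reactants: 1 methyl (2S)-3-hydroxy-2-methylpropanoate
Product: 2 methyl (2S)-3-{[tert-butyl(dimethyl)silyl]oxy}-2-methylpropanoate
Conditions: TBSCl, imidazole, CH2Cl2, 0 °C → rt
Reagents that add atoms: tert-butyldimethylsilyl chloride, CC(C)(C)[Si](C)(C)Cl
Why: Imidazole-mediated silyl ether formation at the primary alcohol; the stereocentre is not involved.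

Step 2
Reactants: 2 methyl (2S)-3-{[tert-butyl(dimethyl)silyl]oxy}-2-methylpropanoate
Product: 3 (2S)-3-{[tert-butyl(dimethyl)silyl]oxy}-2-methylpropanal
Conditions: i-Bu2AlH, CH2Cl2, −78 °C; aq. KNaC4H4O6
Reagents that add atoms: none
Why: Partial ester reduction with i-Bu2AlH should stop at the aldehyde because the aluminium hemiacetal survives at −78 °C, and the α-stereocentre is retained under cold, non-basic conditions.

Step 3
Reactants: 3 (2S)-3-{[tert-butyl(dimethyl)silyl]oxy}-2-methylpropanal; 4 ethyltriphenylphosphonium iodide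
Product: 8 tert-butyl{[(2R,3Z)-4-iodo-2-methylpent-3-en-1-yl]oxy}dimethylsilane, via ethylidenetriphenylphosphorane 5 (not isolated), via (1-iodoethyl)triphenylphosphonium iodide 6 (not isolated), via (1-iodoethylidene)triphenylphosphorane 7 (not isolated)
Conditions: 4, n-BuLi, THF, rt; I2, −78 °C; NaN(SiMe3)2, −20 °C; then 3, −78 → −20 °C
Reagents that add atoms: iodine, II
Why: Stork–Zhao-type Wittig olefination with the α-iodo ylide goes through the kinetically favoured cis-oxaphosphetane and should give the Z-iodoalkene (iodine cis to the chain) without touching the α-stereocentre at −78 °C.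

Step 4
Reactants: 8 tert-butyl{[(2R,3Z)-4-iodo-2-methylpent-3-en-1-yl]oxy}dimethylsilane
Product: 10 tert-butyldimethyl{[(2R,3Z)-2-methyl-4-(tributylstannyl)pent-3-en-1-yl]oxy}silane, via alkenyllithium 9 (not isolated)
Conditions: t-BuLi (2.1 equiv), Et2O, −78 °C; Bu3SnCl, −78 °C → rt
Reagents that add atoms: tributyltin chloride, CCCC[Sn](Cl)(CCCC)CCCC
Why: Iodine–lithium exchange and trapping of the configurationally stable alkenyllithium with Bu3SnCl both proceed with retention, so tin should end up cis to the chain.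

Step 5
Reactants: 10 tert-butyldimethyl{[(2R,3Z)-2-methyl-4-(tributylstannyl)pent-3-en-1-yl]oxy}silane
Product: 11 (2R,3Z)-2-methyl-4-(tributylstannyl)pent-3-en-1-ol
Conditions: Bu4NF, THF, 0 °C → rt
Reagents that add atoms: none
Why: Fluoride-mediated desilylation cleaves the primary silyl ether, while the alkenyl–tin bond is inert to Bu4NF.

Step 6
Reactants: 11 (2R,3Z)-2-methyl-4-(tributylstannyl)pent-3-en-1-ol
Product: 12 (2R,3Z)-2-methyl-4-(tributylstannyl)pent-3-enal
Conditions: Dess–Martin periodinane, pyridine, CH2Cl2, 0 °C; crude product used at once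
Reagents that add atoms: none
Why: Buffered Dess–Martin oxidation should give the β,γ-unsaturated aldehyde without acid or base strong enough to epimerise C2 or move the alkene.

Step 7
Reactants: 12 (2R,3Z)-2-methyl-4-(tributylstannyl)pent-3-enal; 13 2-(triphenylphosphoranylidene)propanal
Product: 14 (2E,4S,5Z)-2,4-dimethyl-6-(tributylstannyl)hepta-2,5-dienal
Conditions: PhMe, 80 °C
Reagents that add atoms: none
Why: Wittig olefination with the stabilised formyl ylide is E-selective (formyl group trans to the chain) and runs under neutral conditions that should spare the α-stereocentre.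

Step 8
Reactants: 14 (2E,4S,5Z)-2,4-dimethyl-6-(tributylstannyl)hepta-2,5-dienal; 15 2-(triphenylphosphoranylidene)butanal
Product: 16 (2E,4E,6S,7Z)-2-ethyl-4,6-dimethyl-8-(tributylstannyl)nona-2,4,7-trienal
Conditions: PhMe, 110 °C
Reagents that add atoms: none
Why: A second Wittig homologation with the stabilised α-ethyl formyl ylide should give the E-configured 2-ethyl enal, the less electrophilic dienal product resisting further homologation.

Step 9
Reactants: 16 (2E,4E,6S,7Z)-2-ethyl-4,6-dimethyl-8-(tributylstannyl)nona-2,4,7-trienal; 17 diethyl [(2E)-3-phenylprop-2-en-1-yl]phosphonate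
Product: 19 tributyl[(2Z,4S,5E,7E,9E,11E)-8-ethyl-4,6-dimethyl-12-phenyldodeca-2,5,7,9,11-pentaen-2-yl]stannane, via lithiated phosphonate 18 (not isolated)
Conditions: 17, LiN(SiMe3)2, THF, −78 °C; then 16, −78 → 0 °C
Reagents that add atoms: none
Why: Horner–Wadsworth–Emmons olefination with the lithiated allylic phosphonate should give the new disubstituted alkene with E geometry and leave the alkenylstannane intact.

Step 10
Reactants: 20 diethyl 2-methylpropanedioate; 21 iodoform
Product: 23 diethyl 2-(diiodomethyl)-2-methylpropanedioate, via sodium malonate enolate 22 (not isolated)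
Conditions: NaH, Et2O, reflux; CHI3, reflux
Reagents that add atoms: none
Why: C-Alkylation of the sodium malonate by iodoform (formal substitution of iodide, through capture of diiodocarbene by the enolate) installs the diiodomethyl group.

Step 11
Reactants: 23 diethyl 2-(diiodomethyl)-2-methylpropanedioate
Product: 24 (2E)-3-iodo-2-methylprop-2-enoic acid
Conditions: KOH, EtOH/H2O, reflux; aq. HCl
Reagents that add atoms: potassium hydroxide, [K+].[OH-]
Why: Saponification followed by decarboxylative anti elimination of iodide (Grob-type fragmentation) should give the iodoacrylic acid as the E isomer, iodine trans to the carboxyl group.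

Step 12
Reactants: 19 tributyl[(2Z,4S,5E,7E,9E,11E)-8-ethyl-4,6-dimethyl-12-phenyldodeca-2,5,7,9,11-pentaen-2-yl]stannane; 24 (2E)-3-iodo-2-methylprop-2-enoic acid
Product: 25 (2E,4Z,6S,7E,9E,11E,13E)-10-ethyl-2,4,6,8-tetramethyl-14-phenyltetradeca-2,4,7,9,11,13-hexaenoic acid
Conditions: Pd(PPh3)4 (cat.), Cu(O2CC4H3S) (thiophene-2-carboxylate of monovalent copper, 1.5 equiv), DMF, 0 °C → rt, dark
Reagents that add atoms: none
Why: Copper-promoted Stille coupling transmetalates the hindered alkenylstannane through copper and couples it with the β-iodoacrylic acid with retention at both alkenes, which should give the 2E,4Z-dienoic acid.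

Step 13
Reactants: 25 (2E,4Z,6S,7E,9E,11E,13E)-10-ethyl-2,4,6,8-tetramethyl-14-phenyltetradeca-2,4,7,9,11,13-hexaenoic acid
Product: 26 (1R,3aR,4R,5S,7aS)-5-ethyl-1,3,4,7-tetramethyl-5-[(1E,3E)-4-phenylbuta-1,3-dien-1-yl]-3a,4,5,7a-tetrahydro-1H-indene-4-carboxylic acid
Conditions: PhMe (0.005 M), BHT (cat.), 100 °C, Ar, dark
Reagents that add atoms: none
Why: Thermal, concerted but asynchronous [4+2] cycloaddition of normal electron demand: the carboxyl-activated C2=C3 alkene of 25 adds suprafacially to the s-cis C7=C8–C9=C10 diene, the C3–C7 bond leading and the C2–C10 bond between the two fully substituted carbons lagging, which creates ring bonds C3a–C7a and C4–C5 of 26. The closest known reaction type is the type 1 intramolecular Diels–Alder reaction of 1,3,8-nonatrienes, as used in biomimetic polyketide cyclisations. The cyclopentene closes through the C3–C7 bond (five-membered ring over the three-atom tether C4=C5–C6, whose cis alkene holds the dienophile beside the diene), and the cyclohexene closes through the [4+2] union itself, the new C8=C9 alkene becoming C6=C7 of the core. The 6S centre (C1 of 26) controls the diene face by allylic 1,3-strain: its hydrogen eclipses the C8 methyl group, the tether reaches the diene from one face and the C6 methyl group points to the other, which sets C7a; the E,E diene and the E dienophile then fix C5 and C4 stereospecifically, and the carboxyl-endo, tether-exo transition state gives the trans ring fusion at C3a. The step needs periselectivity, endo selectivity and facial selectivity: only the C7–C10 diene lies within reach of the three-atom tether, the C8 methyl group raises the s-cis population and clashes with the tether in the tether-endo (cis-fused) arrangement, secondary orbital overlap of the carboxyl group favours the same transition state, and the 1,3-strain element fixes the face.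

Compound list
1 | methyl (2S)-3-hydroxy-2-methylpropanoate | COC(=O)[C@@H](C)CO | starting material
2 | methyl (2S)-3-{[tert-butyl(dimethyl)silyl]oxy}-2-methylpropanoate | COC(=O)[C@@H](C)CO[Si](C)(C)C(C)(C)C | intermediate
3 | (2S)-3-{[tert-butyl(dimethyl)silyl]oxy}-2-methylpropanal | O=C[C@@H](C)CO[Si](C)(C)C(C)(C)C | intermediate
4 | ethyltriphenylphosphonium iodide | CC[P+](c1ccccc1)(c1ccccc1)c1ccccc1.[I-] | starting material
5 | ethylidenetriphenylphosphorane | CC=P(c1ccccc1)(c1ccccc1)c1ccccc1 | intermediate
6 | (1-iodoethyl)triphenylphosphonium iodide | CC(I)[P+](c1ccccc1)(c1ccccc1)c1ccccc1.[I-] | intermediate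
7 | (1-iodoethylidene)triphenylphosphorane | CC(I)=P(c1ccccc1)(c1ccccc1)c1ccccc1 | intermediate
8 | tert-butyl{[(2R,3Z)-4-iodo-2-methylpent-3-en-1-yl]oxy}dimethylsilane | I/C(C)=C\[C@@H](C)CO[Si](C)(C)C(C)(C)C | intermediate
9 | [(2E,4R)-5-{[tert-butyl(dimethyl)silyl]oxy}-4-methylpent-2-en-2-yl]lithium (lithium cis to C4) | [Li]/C(C)=C\[C@@H](C)CO[Si](C)(C)C(C)(C)C | intermediate
10 | tert-butyldimethyl{[(2R,3Z)-2-methyl-4-(tributylstannyl)pent-3-en-1-yl]oxy}silane | CCCC[Sn](CCCC)(CCCC)/C(C)=C\[C@@H](C)CO[Si](C)(C)C(C)(C)C | intermediate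
11 | (2R,3Z)-2-methyl-4-(tributylstannyl)pent-3-en-1-ol | CCCC[Sn](CCCC)(CCCC)/C(C)=C\[C@@H](C)CO | intermediate
12 | (2R,3Z)-2-methyl-4-(tributylstannyl)pent-3-enal | CCCC[Sn](CCCC)(CCCC)/C(C)=C\[C@@H](C)C=O | intermediate
13 | 2-(triphenylphosphoranylidene)propanal | CC(C=O)=P(c1ccccc1)(c1ccccc1)c1ccccc1 | starting material
14 | (2E,4S,5Z)-2,4-dimethyl-6-(tributylstannyl)hepta-2,5-dienal | O=C/C(C)=C/[C@H](C)/C=C(C)\[Sn](CCCC)(CCCC)CCCC | intermediate
15 | 2-(triphenylphosphoranylidene)butanal | CCC(C=O)=P(c1ccccc1)(c1ccccc1)c1ccccc1 | starting material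
16 | (2E,4E,6S,7Z)-2-ethyl-4,6-dimethyl-8-(tributylstannyl)nona-2,4,7-trienal | O=C/C(CC)=C/C(C)=C/[C@H](C)/C=C(C)\[Sn](CCCC)(CCCC)CCCC | intermediate
17 | diethyl [(2E)-3-phenylprop-2-en-1-yl]phosphonate | CCOP(=O)(C/C=C/c1ccccc1)OCC | starting material
18 | lithium (2E)-1-(diethoxyphosphoryl)-3-phenylprop-2-en-1-ide | [Li+].CCOP(=O)([CH-]/C=C/c1ccccc1)OCC | intermediate
19 | tributyl[(2Z,4S,5E,7E,9E,11E)-8-ethyl-4,6-dimethyl-12-phenyldodeca-2,5,7,9,11-pentaen-2-yl]stannane | c1ccccc1/C=C/C=C/C(CC)=C/C(C)=C/[C@H](C)/C=C(C)\[Sn](CCCC)(CCCC)CCCC | intermediate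
20 | diethyl 2-methylpropanedioate | CCOC(=O)C(C)C(=O)OCC | starting material
21 | iodoform | IC(I)I | starting material
22 | sodium 1,3-diethoxy-2-methyl-1,3-dioxopropan-2-ide | [Na+].CCOC(=O)[C-](C)C(=O)OCC | intermediate
23 | diethyl 2-(diiodomethyl)-2-methylpropanedioate | CCOC(=O)C(C)(C(I)I)C(=O)OCC | intermediate
24 | (2E)-3-iodo-2-methylprop-2-enoic acid | C/C(=C\I)C(=O)O | intermediate
25 | (2E,4Z,6S,7E,9E,11E,13E)-10-ethyl-2,4,6,8-tetramethyl-14-phenyltetradeca-2,4,7,9,11,13-hexaenoic acid | c1ccccc1/C=C/C=C/C(CC)=C/C(C)=C/[C@H](C)/C=C(C)\C=C(/C)C(=O)O | intermediate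
26 | (1R,3aR,4R,5S,7aS)-5-ethyl-1,3,4,7-tetramethyl-5-[(1E,3E)-4-phenylbuta-1,3-dien-1-yl]-3a,4,5,7a-tetrahydro-1H-indene-4-carboxylic acid | CC[C@]1(/C=C/C=C/c2ccccc2)C=C(C)[C@H]2[C@H](C)C=C(C)[C@@H]2[C@@]1(C)C(=O)O | target

Total step count: 13. Longest linear sequence: 11 (steps 1–9, 12, 13).

Steps most likely to fail

1. Step 13. The cycloaddition may lose endo/exo control (cis-fused adduct through the tether-endo transition state) or attack the other diene face. A thermal 1,5-hydrogen shift from C6 to C2 across the cis-dienoic acid unit, or polymerisation of the polyene on long heating, may compete. The fallback moves the cycloaddition to the aldehyde oxidation level under Lewis-acid catalysis; it sets out from 24 and 19 and returns at 26. Acid 24 is reduced with LiAlH4 (Et2O, 0 °C) to (2E)-3-iodo-2-methylprop-2-en-1-ol F1, which MnO2 (CH2Cl2, rt) oxidises to (2E)-3-iodo-2-methylprop-2-enal F2. Copper-promoted Stille coupling of F2 with 19 under the conditions of step 12 should give (2E,4Z,6S,7E,9E,11E,13E)-10-ethyl-2,4,6,8-tetramethyl-14-phenyltetradeca-2,4,7,9,11,13-hexaenal F3. The more electrophilic enal is cyclised with Me2AlCl in CH2Cl2 at −78 °C, far below the temperature of the hydrogen shift and with a stronger endo preference, to (1R,3aR,4R,5S,7aS)-5-ethyl-1,3,4,7-tetramethyl-5-[(1E,3E)-4-phenylbuta-1,3-dien-1-yl]-3a,4,5,7a-tetrahydro-1H-indene-4-carbaldehyde F4. Pinnick oxidation (NaClO2, NaH2PO4, 2-methylbut-2-ene, t-BuOH/H2O) then gives 26.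

2. Step 7. The β,γ-unsaturated α-methyl aldehyde may epimerise at C2 or move its alkene into conjugation while the weakly nucleophilic formyl ylide reacts slowly at 80 °C. The fallback sets out from 12 and returns at 14. Aldehyde 12 is treated at 0 °C → rt in CH2Cl2 with the more nucleophilic ethyl 2-(triphenylphosphoranylidene)propanoate to give ethyl (2E,4S,5Z)-2,4-dimethyl-6-(tributylstannyl)hepta-2,5-dienoate F5. Reduction with i-Bu2AlH (CH2Cl2, −78 °C) gives (2E,4S,5Z)-2,4-dimethyl-6-(tributylstannyl)hepta-2,5-dien-1-ol F6, and MnO2 (CH2Cl2, rt) oxidises F6 to 14.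

3. Step 3. The iodo-ylide olefination may stall, lose Z-selectivity, over-iodinate through ylide disproportionation, or partly epimerise aldehyde 3 under the basic conditions. The fallback builds the trisubstituted alkene by stepwise cross-coupling; it sets out from 3 and returns at 10. Corey–Fuchs dibromo-olefination (CBr4, PPh3, CH2Cl2, 0 °C) gives tert-butyl{[(2R)-4,4-dibromo-2-methylbut-3-en-1-yl]oxy}dimethylsilane F7. Trans-selective Negishi monomethylation (MeZnCl, PdCl2(DPEphos) cat., THF, 0 °C → rt) replaces the bromine trans to the chain and should give tert-butyl{[(2R,3Z)-4-bromo-2-methylpent-3-en-1-yl]oxy}dimethylsilane F8. Bromine–lithium exchange and stannylation as in step 4 (t-BuLi, Et2O, −78 °C; Bu3SnCl) then give 10.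

Further compounds
F1 | step 13 | (2E)-3-iodo-2-methylprop-2-en-1-ol | OC/C(C)=C/I
F2 | step 13 | (2E)-3-iodo-2-methylprop-2-enal | O=C/C(C)=C/I
F3 | step 13 | (2E,4Z,6S,7E,9E,11E,13E)-10-ethyl-2,4,6,8-tetramethyl-14-phenyltetradeca-2,4,7,9,11,13-hexaenal | c1ccccc1/C=C/C=C/C(CC)=C/C(C)=C/[C@H](C)/C=C(C)\C=C(/C)C=O
F4 | step 13 | (1R,3aR,4R,5S,7aS)-5-ethyl-1,3,4,7-tetramethyl-5-[(1E,3E)-4-phenylbuta-1,3-dien-1-yl]-3a,4,5,7a-tetrahydro-1H-indene-4-carbaldehyde | CC[C@]1(/C=C/C=C/c2ccccc2)C=C(C)[C@H]2[C@H](C)C=C(C)[C@@H]2[C@@]1(C)C=O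
F5 | step 7 | ethyl (2E,4S,5Z)-2,4-dimethyl-6-(tributylstannyl)hepta-2,5-dienoate | CCOC(=O)/C(C)=C/[C@H](C)/C=C(C)\[Sn](CCCC)(CCCC)CCCC
F6 | step 7 | (2E,4S,5Z)-2,4-dimethyl-6-(tributylstannyl)hepta-2,5-dien-1-ol | OC/C(C)=C/[C@H](C)/C=C(C)\[Sn](CCCC)(CCCC)CCCC
F7 | step 3 | tert-butyl{[(2R)-4,4-dibromo-2-methylbut-3-en-1-yl]oxy}dimethylsilane | BrC(Br)=C[C@@H](C)CO[Si](C)(C)C(C)(C)C
F8 | step 3 | tert-butyl{[(2R,3Z)-4-bromo-2-methylpent-3-en-1-yl]oxy}dimethylsilane | Br/C(C)=C\[C@@H](C)CO[Si](C)(C)C(C)(C)C
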